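The numbers in the tables were computed for substances that don't exist.

The birch run shows 8% of open intermediate after 0.667 min. Its climb constant, the pseudo-first-order share of substrate opened per minute, therefore reads 0.120 min⁻¹. The choice for the next run is whether to keep this charge of free catalyst and when to stop.

| setting | birch | flask |
|---|---|---|
| substrate | 0.50 M | 0.50 M |
| partner | 0.55 M | 0.550 M |
| free catalyst | 5 mM | 5.0 mM |
| remark | the very flask that is asked about, followed so far |  |
| time |  | 1.0 h |

birch run (percent of the substrate charged)

| time / min | open intermediate / % | product / % |
|---|---|---|
| 0.667 | 8 | 2 |
| 1.33 | 11 | 0 |
| 3.00 | 16 | 7 |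
| 6.00 | 10 | 12 |
| 15.0 | 5 | 21 |
| 30.0 | 3 | 27 |

(each reading ± 1.5 percentage points)

- percentages count the substrate that a species holds: one idle adduct counts as two
- product is meant together with its idle adduct
- the earlier runs were read with a standard deviation of 1.5 percentage points
- candidate steps: substrate + free catalyst <-> free catalyst + open intermediate; free catalyst + open intermediate <-> catalyst intermediate; partner + catalyst intermediate -> free catalyst + product; substrate + product <-> idle adduct; open intermediate -> decomposed reagent; 2 partner -> homo dimer
- in an amount of product, one idle adduct counts as one product

- time up to 1.0 h at which open intermediate stands highest, in min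
- the amount of open intermediate, in percent of the substrate charged, at that time
- earliest time at which at least nineteen twentieths of that best amount are there, in min
- latest time at which they still are

At the top of the curve, making equals loss, so open intermediate over substrate equals the climb constant over the loss constant. Call this the peak ratio. Substrate falling at the climb constant stands near 69.8% at 3.00 min, and the highest reading, 16%, stands there, so this reckoning reads a peak ratio of 0.229.

In powers of ten the ratio is −0.640. For two first-order steps in a row, the logarithm of the top height is that logarithm divided by one minus the ratio, which gives −0.830, a height of 14.8%. The candidate steps open substrate on free catalyst, so the reckoning takes the ratio as proportional to that charge, with the loss constant held. The decision is to leave the charge as it is and stop near 3.00 min, since the reading has sunk to 10% by 6.00 min.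

The forecast gives a lower height, 14% at 2.7 min, with the window from 2 min to 0.063 h, and says “The peak is sharp”. The birch flask gives 13.8% at 2.32 min, with the window from 1.58 min to 0.0559 h.

    substrate + free catalyst ⇌ free catalyst + open intermediate (K = 0.770, k = 37.5 M⁻¹ min⁻¹)
    free catalyst + open intermediate ⇌ catalyst intermediate (K = 1.76 M⁻¹, k = 46.5 M⁻¹ min⁻¹)
    partner + catalyst intermediate → free catalyst + product (k = 331 M⁻¹ min⁻¹)
    substrate + product ⇌ idle adduct, settled at all times (K = 3.70 M⁻¹)
    open intermediate → decomposed reagent (k = 0.474 min⁻¹)
    2 partner → homo dimer (k = 0.143 M⁻¹ min⁻¹)

At that top the birch flask holds open intermediate over substrate at 0.204, against the peak ratio of 0.229, and its height lies under the reckoned one. The neighbour flask, charged with 0.0020 M of free catalyst, is reckoned at a scaled peak ratio of 0.0917. Its logarithm is −1.04, which gives a height of 7.21%. That neighbour flask reaches 8.74%, which is more than the reckoned 7.21% and less than the 13.8% of the birch flask. After 1.0 h that neighbour flask holds 3.02% of substrate and 10.9% of product, all its forms counted.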